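**Retrosynthetic overview**
- The target is taken back to alcohol 17 by cutting the C5–prenyl bond (Pd-catalysed C-prenylation of the acyl-dione), and 17 to ketone 16 by cutting the C1′–CH3 bond (methyl addition).
- The strategy rests on C2 of the dihydrofuran ring (O1–C2–C3–C3a–C7a): it is the only atom bonded to O1, to C3 and to the C1′ side chain. The ring is therefore opened as a [4+1] adduct of one ylide carbon on the O1=C7a–C3a=C3 oxadiene of a 2-methylene acyl-trione, made from the C3a Mannich base 8 and the quininium or quinidinium ylide of 1-bromo-6-methylhept-5-en-2-one.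
- Mannich base 8 comes from trione 7, whose quaternary C7 is set by Pd-catalysed enantioselective dearomatising prenylation of C-methylated phlorisobutyrophenone. A chlorine is parked on the free ring carbon (the later C3a) for that step, because an unblocked ring CH would take the prenyl group and stay aromatic.
- Ring order: the carbocycle is carried over from the benzene ring by dearomatisation; the dihydrofuran is closed second, in the key step.

Key step: step 8

Remark 1: the cyclic polyketones 6–8 and 14–17 exist as enols; they are drawn and named as triketo tautomers, so ring CH carbons drawn sp3 (C3a, C5) are not stereocentres, and CIP descriptors refer to these drawings. Locants C2–C7a and C1′ are those of the target's benzofuran skeleton.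
Remark 2: the sense of induction of the Trost ligand (steps 3 and 10) and of the cinchona-derived leaving group (step 8) is not asserted; a test run shows which ligand enantiomer, or which alkaloid's salt, delivers the drawn configuration.

Step 1
Reactants: 1 2,4,6-trihydroxytoluene; 2 2-methylpropanoyl chloride
Product: 3 1-(2,4,6-trihydroxy-3-methylphenyl)-2-methylpropan-1-one
Conditions: AlCl3 (3.5 equiv), PhNO2/CH2Cl2, 0 → 50 °C; aq. HCl
Reagents that add atoms: none
Why: Friedel–Crafts C-acylation of the electron-rich triol, whose two free ring positions are equivalent, so one regioisomer should form.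

Step 2
Reactants: 3 1-(2,4,6-trihydroxy-3-methylphenyl)-2-methylpropan-1-one
Product: 4 1-(3-chloro-2,4,6-trihydroxy-5-methylphenyl)-2-methylpropan-1-one
Conditions: SO2Cl2 (1.0 equiv), Et2O, 0 °C
Reagents that add atoms: sulfuryl chloride, O=S(=O)(Cl)Cl
Why: Electrophilic aromatic chlorination at the only free ring position, which blocks that carbon for the next step.

Step 3
Reactants: 4 1-(3-chloro-2,4,6-trihydroxy-5-methylphenyl)-2-methylpropan-1-one; 5 3-methylbut-2-en-1-yl acetate (prenyl acetate)
Product: 6 (2R)-4-chloro-2-methyl-2-(3-methylbut-2-en-1-yl)-6-(2-methylpropanoyl)cyclohexane-1,3,5-trione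
Conditions: Pd2(dba)3·CHCl3 (2.5 mol %), DACH-phenyl Trost ligand (7.5 mol %, whichever enantiomer delivers (2R)-6), Cs2CO3 (1.1 equiv), THF, 0 °C → rt
Reagents that add atoms: none
Why: Pd-catalysed asymmetric allylic alkylation (Tsuji–Trost) of the phenolate with dearomatisation: with the chlorinated and acylated carbons deactivated, the methylated carbon is the preferred site, attack at the unhindered prenyl terminus gives the linear prenyl group, and the chiral ligand selects the face that sets the quaternary centre (C7 of the target).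

Step 4
Reactants: 6 (2R)-4-chloro-2-methyl-2-(3-methylbut-2-en-1-yl)-6-(2-methylpropanoyl)cyclohexane-1,3,5-trione
Product: 7 (2S)-2-methyl-2-(3-methylbut-2-en-1-yl)-4-(2-methylpropanoyl)cyclohexane-1,3,5-trione
Conditions: Zn dust (5 equiv), AcOH/THF, rt
Reagents that add atoms: none
Why: Zinc reduction of the C–Cl bond of an α-chloro-β-dicarbonyl (dehalogenation of an α-halo ketone) restores the ring CH and leaves the quaternary centre, the alkene and the acyl group untouched (the descriptor changes only through CIP priorities).

Step 5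
Reactants: 7 (2S)-2-methyl-2-(3-methylbut-2-en-1-yl)-4-(2-methylpropanoyl)cyclohexane-1,3,5-trione
Product: 8 (2S)-4-[(dimethylamino)methyl]-2-methyl-2-(3-methylbut-2-en-1-yl)-6-(2-methylpropanoyl)cyclohexane-1,3,5-trione (isolated as the ammonium enolate inner salt)
Conditions: CH2=NMe2+ I− (1.1 equiv), CH2Cl2, 0 °C → rt; then aq. NaHCO3 (1 equiv)
Reagents that add atoms: N,N-dimethylmethyleneiminium iodide (Eschenmoser's salt), C=[N+](C)C.[I-]
Why: Mannich reaction of the only unsubstituted enolic ring carbon (C3a) with a preformed iminium salt under aprotic conditions, which should avoid the methylene-bridged dimers that aqueous formaldehyde gives.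

Step 6
Reactants: 9 6-methylhept-5-en-2-one
Product: 11 1-bromo-6-methylhept-5-en-2-one, via silyl enol ether 10 (not isolated)
Conditions: LDA, THF, −78 °C; TMSCl; then NBS, THF, −78 → 0 °C
Reagents that add atoms: N-bromosuccinimide, O=C1CCC(=O)N1Br
Why: Kinetic deprotonation at the methyl group, trapping as the less substituted silyl enol ether and bromination with NBS, which should react with the enol ether far faster than with the trisubstituted alkene (regioselective α-bromination through a silyl enol ether).

Step 7
Reactants: 11 1-bromo-6-methylhept-5-en-2-one; 12 quinine or quinidine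
Product: 13 N-(6-methyl-2-oxohept-5-en-1-yl)quininium or -quinidinium bromide (alkylated at the quinuclidine nitrogen)
Conditions: THF, rt, 16 h; filter
Reagents that add atoms: none
Why: Menshutkin quaternisation (SN2) of the more nucleophilic quinuclidine nitrogen by the activated α-bromoketone.

Step 8
Reactants: 8 (2S)-4-[(dimethylamino)methyl]-2-methyl-2-(3-methylbut-2-en-1-yl)-6-(2-methylpropanoyl)cyclohexane-1,3,5-trione; 13 N-(6-methyl-2-oxohept-5-en-1-yl)quininium or -quinidinium bromide (whichever gives (2S,7S)-16)
Product: 16 (2S,7S)-7-methyl-2-(5-methylhex-4-enoyl)-7-(3-methylbut-2-en-1-yl)-5-(2-methylpropanoyl)-2,3-dihydro-1-benzofuran-4,6(5H,7H)-dione, via quaternised Mannich base 14 (not isolated), via methylene trione 15 (not isolated)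
Conditions: MeI (1.0 equiv), Cs2CO3 (0.55 equiv), MeCN, 0 °C; then 13 (1.2 equiv), Cs2CO3 (3 equiv), CH2Cl2/MeCN, −20 °C → rt
Reagents that add atoms: none
Why: N-Methylation turns the amine into a leaving group and base-induced E1cB loss of trimethylamine gives the 2-methylene acyl-trione 15, an ortho-quinone-methide analogue held as its C5 triketonate; the ammonium ylide from 13 adds in Michael fashion to the exocyclic CH2 (C2–C3 bond) and the resulting enolate oxygen displaces the quinuclidinium group at C2 (O1–C2 bond). The closest known reaction type is the [4+1] annulation of ammonium ylides with ortho-quinone methides and alkylidene 1,3-diones to 2-acyl-2,3-dihydrofurans. The dihydrofuran ring closes by 5-exo-tet SN2 substitution. C2 is controlled by the chiral amine leaving group: the betaine should epimerise at C2 through the ylide faster than it cyclises, so both diastereomers drain through the faster-closing one, which closes with inversion to give (2S) with the alkaloid chosen as in remark 2. The step needs closure through O7a and not O4: with excess Cs2CO3 the first negative charge sits in the cesium-bound C4/C6/isobutyryl triketonate, so the second, more basic charge created by the Michael addition should reside mainly on O7a and make it the nucleophilic oxygen. C7 is quaternary and is not touched.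

Step 9
Reactants: 16 (2S,7S)-7-methyl-2-(5-methylhex-4-enoyl)-7-(3-methylbut-2-en-1-yl)-5-(2-methylpropanoyl)-2,3-dihydro-1-benzofuran-4,6(5H,7H)-dione
Product: 17 (2S,7S)-2-[(2S)-2-hydroxy-6-methylhept-5-en-2-yl]-7-methyl-7-(3-methylbut-2-en-1-yl)-5-(2-methylpropanoyl)-2,3-dihydro-1-benzofuran-4,6(5H,7H)-dione
Conditions: MeTi(OiPr)3 (3 equiv, preformed in THF), THF, −40 °C → rt; aq. NH4Cl
Reagents that add atoms: methyltitanium triisopropoxide, C[Ti](OC(C)C)(OC(C)C)OC(C)C
Why: The non-chelating titanium reagent first converts the acidic core into its titanium triketonate (methane lost), which protects the ring carbonyls, and then adds to the side-chain ketone in a polar Felkin–Anh transition state with the C2–O1 bond anti to the incoming methyl and the methyl passing the C2 hydrogen, which should set C1′ (S); O1 is a vinylogous ester oxygen and too weak a donor to impose the opposite chelate mode.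

Step 10
Reactants: 17 (2S,7S)-2-[(2S)-2-hydroxy-6-methylhept-5-en-2-yl]-7-methyl-7-(3-methylbut-2-en-1-yl)-5-(2-methylpropanoyl)-2,3-dihydro-1-benzofuran-4,6(5H,7H)-dione; 5 3-methylbut-2-en-1-yl acetate
Product: 18 (2S,5R,7S)-2-[(2S)-2-hydroxy-6-methylhept-5-en-2-yl]-7-methyl-5,7-bis(3-methylbut-2-en-1-yl)-5-(2-methylpropanoyl)-2,3-dihydro-1-benzofuran-4,6(5H,7H)-dione (target)
Conditions: Pd2(dba)3·CHCl3 (5 mol %), the matched enantiomer of the DACH-phenyl Trost ligand (15 mol %), Cs2CO3 (1.1 equiv), THF, 0 °C → rt
Reagents that add atoms: none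
Why: Tsuji–Trost C-prenylation of the cesium triketonate at C5, with O-prenylation reversible under Pd(0) and the tertiary alcohol not ionised by carbonate; the prenyl group should enter on the ring face that carries the C7 methyl (anti to the C7 prenyl), the face the substrate slightly prefers and the ligand is chosen to reinforce, which sets C5 (R).

**Compound list**
1 | 2,4,6-trihydroxytoluene (2-methylbenzene-1,3,5-triol) | Cc1c(O)cc(O)cc1O | starting material
2 | 2-methylpropanoyl chloride | CC(C)C(Cl)=O | starting material
3 | 1-(2,4,6-trihydroxy-3-methylphenyl)-2-methylpropan-1-one | CC(C)C(=O)c1c(O)cc(O)c(C)c1O | intermediate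
4 | 1-(3-chloro-2,4,6-trihydroxy-5-methylphenyl)-2-methylpropan-1-one | CC(C)C(=O)c1c(O)c(C)c(O)c(Cl)c1O | intermediate
5 | 3-methylbut-2-en-1-yl acetate (prenyl acetate) | CC(C)=CCOC(C)=O | starting material
6 | (2R)-4-chloro-2-methyl-2-(3-methylbut-2-en-1-yl)-6-(2-methylpropanoyl)cyclohexane-1,3,5-trione | ClC1C(=O)[C@](C)(CC=C(C)C)C(=O)C(C(=O)C(C)C)C1=O | intermediate
7 | (2S)-2-methyl-2-(3-methylbut-2-en-1-yl)-4-(2-methylpropanoyl)cyclohexane-1,3,5-trione | C1C(=O)[C@](C)(CC=C(C)C)C(=O)C(C(=O)C(C)C)C1=O | intermediate
8 | (2S)-4-[(dimethylamino)methyl]-2-methyl-2-(3-methylbut-2-en-1-yl)-6-(2-methylpropanoyl)cyclohexane-1,3,5-trione | CN(C)CC1C(=O)[C@](C)(CC=C(C)C)C(=O)C(C(=O)C(C)C)C1=O | intermediate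
9 | 6-methylhept-5-en-2-one | CC(C)=CCCC(C)=O | starting material
10 | trimethyl[(6-methylhepta-1,5-dien-2-yl)oxy]silane (silyl enol ether, not isolated) | C=C(CCC=C(C)C)O[Si](C)(C)C | intermediate
11 | 1-bromo-6-methylhept-5-en-2-one | CC(C)=CCCC(=O)CBr | intermediate
12 | quinine or quinidine (stereochemistry of the alkaloid not drawn here or in 13) | COC1=CC2=C(C=CN=C2C=C1)C(C3CC4CCN3CC4C=C)O | starting material
13 | N-(6-methyl-2-oxohept-5-en-1-yl)quininium or -quinidinium bromide | COC1=CC2=C(C=CN=C2C=C1)C(C3CC4CC[N+]3(CC(=O)CCC=C(C)C)CC4C=C)O.[Br-] | intermediate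
14 | trimethylammonium iodide of 8 (quaternised Mannich base, present as its enolate betaine, not isolated) | C[N+](C)(C)CC1C(=O)[C@](C)(CC=C(C)C)C(=O)C(C(=O)C(C)C)C1=O.[I-] | intermediate
15 | (2R)-2-methyl-4-methylidene-2-(3-methylbut-2-en-1-yl)-6-(2-methylpropanoyl)cyclohexane-1,3,5-trione (methylene trione, not isolated) | C=C1C(=O)[C@](C)(CC=C(C)C)C(=O)C(C(=O)C(C)C)C1=O | intermediate
16 | (2S,7S)-7-methyl-2-(5-methylhex-4-enoyl)-7-(3-methylbut-2-en-1-yl)-5-(2-methylpropanoyl)-2,3-dihydro-1-benzofuran-4,6(5H,7H)-dione | CC(C)=CCCC(=O)[C@@H]1CC2=C(O1)[C@](C)(CC=C(C)C)C(=O)C(C(=O)C(C)C)C2=O | intermediate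
17 | (2S,7S)-2-[(2S)-2-hydroxy-6-methylhept-5-en-2-yl]-7-methyl-7-(3-methylbut-2-en-1-yl)-5-(2-methylpropanoyl)-2,3-dihydro-1-benzofuran-4,6(5H,7H)-dione | CC(C)=CCC[C@](C)(O)[C@@H]1CC2=C(O1)[C@](C)(CC=C(C)C)C(=O)C(C(=O)C(C)C)C2=O | intermediate
18 | (2S,5R,7S)-2-[(2S)-2-hydroxy-6-methylhept-5-en-2-yl]-7-methyl-5,7-bis(3-methylbut-2-en-1-yl)-5-(2-methylpropanoyl)-2,3-dihydro-1-benzofuran-4,6(5H,7H)-dione | CC(C)=CCC[C@](C)(O)[C@@H]1CC2=C(O1)[C@](C)(CC=C(C)C)C(=O)[C@](CC=C(C)C)(C(=O)C(C)C)C2=O | target

**Step count**
Total step count: 10.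
Longest linear sequence: 8 steps (1, 2, 3, 4, 5, 8, 9, 10); steps 6 and 7 form the side branch that joins at step 8.

**Steps most likely to fail**

Step 8. What may go wrong: the betaine may close through the C4 oxygen instead of the C7a oxygen, the methide may condense with itself before the ylide adds, or the two betaine diastereomers may be poorly discriminated, giving weak control at C2. Fallback: annulate on the aromatic ring first and dearomatise afterwards. Setting out from 3, aminomethylation with Eschenmoser's salt should give the aromatic Mannich base 1-{3-[(dimethylamino)methyl]-2,4,6-trihydroxy-5-methylphenyl}-2-methylpropan-1-one F1. Methyl iodide converts it in the flask into its trimethylammonium iodide F2, from which Cs2CO3 releases the ortho-quinone methide 3,5-dihydroxy-2-methyl-6-methylidene-4-(2-methylpropanoyl)cyclohexa-2,4-dien-1-one F3. The ylide from 13 (in the alkaloid series that gives (2S)-F4) adds to F3, and closure should go through the free hydroxyl para to the acyl group, the ortho hydroxyl being held in the hydrogen bond to the isobutyryl carbonyl. This gives the aromatic dihydrobenzofuran 1-[(2S)-4,6-dihydroxy-7-methyl-5-(2-methylpropanoyl)-2,3-dihydro-1-benzofuran-2-yl]-5-methylhex-4-en-1-one F4. Prenylation of F4 under the Pd conditions of step 3, here with the (R,R)-DACH-phenyl Trost ligand, then dearomatises at the methylated carbon C7 and rejoins the route at 16.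

Step 3. What may go wrong: poor enantioface discrimination at the methylated carbon, or competing O-prenylation and attack at the chlorinated carbon under Pd catalysis. Fallback: classical dearomatisation followed by resolution. Setting out from 4, prenyl bromide with NaOMe in MeOH at 0 °C should give the racemic chloro-trione 4-chloro-2-methyl-2-(3-methylbut-2-en-1-yl)-6-(2-methylpropanoyl)cyclohexane-1,3,5-trione F5. Zinc in acetic acid then gives the racemic trione 2-methyl-2-(3-methylbut-2-en-1-yl)-4-(2-methylpropanoyl)cyclohexane-1,3,5-trione F6. F6 is resolved by preparative chromatography on a chiral stationary phase (or by crystallising its quinine salt), and the (2S) enantiomer rejoins the route at 7.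

Step 10. What may go wrong: prenylation of the hindered triketonate may be reversible or O-selective, and facial control at C5 may be insufficient. Fallback: introduce the smaller allyl group and build the prenyl terminus afterwards. Setting out from 17, Pd/Trost-ligand allylation with allyl acetate and Cs2CO3 should give (2S,5R,7S)-2-[(2S)-2-hydroxy-6-methylhept-5-en-2-yl]-7-methyl-7-(3-methylbut-2-en-1-yl)-5-(2-methylpropanoyl)-5-(prop-2-en-1-yl)-2,3-dihydro-1-benzofuran-4,6(5H,7H)-dione F7. Cross-metathesis of F7 with 2-methylbut-2-ene (Grubbs second-generation catalyst, CH2Cl2, 40 °C), under which the existing trisubstituted alkenes only exchange degenerately, then arrives at 18.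

**Further compounds**
F1 | step 8 | 1-{3-[(dimethylamino)methyl]-2,4,6-trihydroxy-5-methylphenyl}-2-methylpropan-1-one | CC(C)C(=O)c1c(O)c(C)c(O)c(CN(C)C)c1O
F2 | step 8 | trimethylammonium iodide of F1 | CC(C)C(=O)c1c(O)c(C)c(O)c(C[N+](C)(C)C)c1O.[I-]
F3 | step 8 | 3,5-dihydroxy-2-methyl-6-methylidene-4-(2-methylpropanoyl)cyclohexa-2,4-dien-1-one | C=C1C(=O)C(C)=C(O)C(C(=O)C(C)C)=C1O
F4 | step 8 | 1-[(2S)-4,6-dihydroxy-7-methyl-5-(2-methylpropanoyl)-2,3-dihydro-1-benzofuran-2-yl]-5-methylhex-4-en-1-one | CC(C)=CCCC(=O)[C@@H]1Cc2c(O1)c(C)c(O)c(C(=O)C(C)C)c2O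
F5 | step 3 | racemic 4-chloro-2-methyl-2-(3-methylbut-2-en-1-yl)-6-(2-methylpropanoyl)cyclohexane-1,3,5-trione | ClC1C(=O)C(C)(CC=C(C)C)C(=O)C(C(=O)C(C)C)C1=O
F6 | step 3 | racemic 2-methyl-2-(3-methylbut-2-en-1-yl)-4-(2-methylpropanoyl)cyclohexane-1,3,5-trione | C1C(=O)C(C)(CC=C(C)C)C(=O)C(C(=O)C(C)C)C1=O
F7 | step 10 | (2S,5R,7S)-2-[(2S)-2-hydroxy-6-methylhept-5-en-2-yl]-7-methyl-7-(3-methylbut-2-en-1-yl)-5-(2-methylpropanoyl)-5-(prop-2-en-1-yl)-2,3-dihydro-1-benzofuran-4,6(5H,7H)-dione | CC(C)=CCC[C@](C)(O)[C@@H]1CC2=C(O1)[C@](C)(CC=C(C)C)C(=O)[C@](CC=C)(C(=O)C(C)C)C2=O
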